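**Plan**

1. Retrosynthesis, ring A numbered C1 (OH), C2 (OAr), C3–C5 (Br), C6 (H), ring B C1' (O), C2' (Br): cut the O–CH3 bond of a methyl-protected phenol, then C4–Br back to C4–N (Sandmeyer), then C3–Br and C5–Br (both ortho to that nitrogen), then C4–N (azo coupling para to the C1 hydroxyl), and last C2'–Br, whose carbon is rejoined to the ether oxygen it lost to give dibenzo[b,e][1,4]dioxin.
2. Enabling feature: the C1–OH of ring A and the C2'–Br of ring B both stand ortho to the bridging oxygen, so they are the two ends left when one aryl C–O bond of the central 1,4-dioxin ring of the symmetric heterocycle is cut.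
3. Forward: no ring is built. Both benzene rings and the diaryl ether arrive in dibenzodioxin, the central ring is opened in step 1 (C2'–Li, then C2'–Br), and ring A is then dressed in the order N at C4, Br at C3 and C5, Br at C4, release of the hydroxyl.
4. Stereochemistry: the target has no stereocentre and no stereogenic double bond. The only stereo element on the way is the E azo bond of 7 and 8, which is destroyed in step 4.

Key step: step 1

**Route**

Step 1
Reactants: 1 dibenzo[b,e][1,4]dioxin; 2 1,2-dibromo-1,1,2,2-tetrachloroethane
Product: 4 2-(2-bromophenoxy)phenol, via dilithio dianion 3 (not isolated)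
Conditions: Li powder (3 equiv), 4,4'-di-tert-butylbiphenyl (DTBB, 10 mol %), THF, 0 °C; filtration from unreacted Li under Ar; cannulation into 2 (1.2 equiv), THF, −78 °C; then 1 M HCl
Reagents that add atoms: 1,2-dibromo-1,1,2,2-tetrachloroethane (compound 2), BrC(Cl)(Cl)C(Cl)(Cl)Br
Why: Arene-catalysed reductive lithiation: the DTBB radical anion passes an electron to 1, the resulting radical anion breaks one aryl C–O bond, and a second electron gives dianion 3, a lithium phenoxide on ring A and an ortho-aryllithium on ring B. The closest known reaction type is the lithium/arene reductive opening of dibenzo-fused six-membered diheterocycles with electrophile capture, combined with halophilic bromination of an aryllithium by a vicinal dibromide, which then loses bromide and tetrachloroethene. No ring is closed (the central 1,4-dioxin ring is opened) and no stereocentre arises. The step needs single cleavage and bromination at carbon only. The four C–O bonds of 1 are equivalent by symmetry, so any first cleavage gives the same dianion, and the doubly charged 3 should be much harder to reduce than 1 at 0 °C. Removing the metal before the bromine donor is met, and inverse addition at −78 °C, should let the aryllithium, far more nucleophilic than the phenoxide, take the bromine without reduction of the new C–Br bond.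

Step 2
Reactants: 4 2-(2-bromophenoxy)phenol; 5 aniline
Product: 7 2-(2-bromophenoxy)-4-[(E)-phenyldiazenyl]phenol, via benzenediazonium chloride 6 (not isolated)
Conditions: 5, NaNO2, 2 M HCl, 0–5 °C; then added to 4, NaOH, H2O/THF, 0–5 °C; AcOH to pH 5
Reagents that add atoms: sodium nitrite (NaNO2), [Na+].[O-]N=O
Why: Diazotisation followed by azo coupling (electrophilic aromatic substitution) should take the weakly electrophilic diazonium ion 6 only to the phenoxide ring of 4, at the unhindered position para to the oxygen, because ring B is an unactivated bromoaryl ether; the azo bond forms in the more stable E geometry.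

Step 3
Reactants: 7 2-(2-bromophenoxy)-4-[(E)-phenyldiazenyl]phenol
Product: 8 (E)-1-[3-(2-bromophenoxy)-4-methoxyphenyl]-2-phenyldiazene
Conditions: MeI, K2CO3, DMF, rt
Reagents that add atoms: iodomethane, CI
Why: Williamson O-methylation (SN2) of the acidic azo-phenol masks the hydroxyl, so that the later amino arene is not oxidised to a quinone imine by the brominating agent and the amine alone controls the orientation.

Step 4
Reactants: 8 (E)-1-[3-(2-bromophenoxy)-4-methoxyphenyl]-2-phenyldiazene
Product: 9 3-(2-bromophenoxy)-4-methoxyaniline
Conditions: Na2S2O4 (excess), EtOH/H2O, 80 °C; co-formed aniline removed by steam distillation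
Reagents that add atoms: none
Why: Dithionite reduction cleaves the azo N=N bond through the hydrazo compound into two amines and leaves the aryl bromide and both ethers untouched, so the nitrogen placed by azo coupling is unmasked as a primary amine para to the methoxy group.

Step 5
Reactants: 9 3-(2-bromophenoxy)-4-methoxyaniline
Product: 10 2,6-dibromo-3-(2-bromophenoxy)-4-methoxyaniline
Conditions: NBS (2.05 equiv), MeCN, 0 °C to rt, dark
Reagents that add atoms: N-bromosuccinimide, O=C1CCC(=O)N1Br
Why: Electrophilic aromatic bromination is governed by the amino group: its para position carries OMe, so both bromines should enter ortho to nitrogen, at sites that are also ortho and para to the aryloxy oxygen, whereas the remaining ring A hydrogen is meta to nitrogen and ring B is deactivated by its bromine.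

Step 6
Reactants: 10 2,6-dibromo-3-(2-bromophenoxy)-4-methoxyaniline
Product: 12 1,2,3-tribromo-4-(2-bromophenoxy)-5-methoxybenzene, via arenediazonium bromide 11 (not isolated)
Conditions: NaNO2, 48% aq HBr/AcOH, 0–5 °C; then CuBr, 48% aq HBr, 60 °C
Reagents that add atoms: hydrogen bromide (48% aqueous), Br; CuBr (bromine-transfer mediator), Br[Cu]
Why: Sandmeyer reaction: diazotisation to 11 and electron transfer from CuBr give the aryl radical, which takes bromine from the CuBr2 so formed, putting the third contiguous bromine on the carbon that no direct bromination could reach; any ether cleavage by the warm acid would only anticipate step 7.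

Step 7
Reactants: 12 1,2,3-tribromo-4-(2-bromophenoxy)-5-methoxybenzene
Product: 13 3,4,5-tribromo-2-(2-bromophenoxy)phenol
Conditions: BBr3, CH2Cl2, −78 °C to rt; then H2O
Reagents that add atoms: none
Why: BBr3 ether cleavage: coordination to the methoxy oxygen and SN2 attack of bromide on the methyl carbon free the phenol after hydrolysis, while the diaryl ether, which offers no sp3 carbon, and the four aryl bromides are inert.

**Compound list**

1 | dibenzo[b,e][1,4]dioxin | c1ccc2Oc3ccccc3Oc2c1 | starting material
2 | 1,2-dibromo-1,1,2,2-tetrachloroethane | BrC(Cl)(Cl)C(Cl)(Cl)Br | starting material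
3 | lithium 2-(2-lithiophenoxy)phenolate | [Li]c1ccccc1Oc1ccccc1O[Li] | intermediate
4 | 2-(2-bromophenoxy)phenol | Oc1ccccc1Oc1ccccc1Br | intermediate
5 | aniline | Nc1ccccc1 | starting material
6 | benzenediazonium chloride | N#[N+]c1ccccc1.[Cl-] | intermediate
7 | 2-(2-bromophenoxy)-4-[(E)-phenyldiazenyl]phenol | Oc1ccc(/N=N/c2ccccc2)cc1Oc1ccccc1Br | intermediate
8 | (E)-1-[3-(2-bromophenoxy)-4-methoxyphenyl]-2-phenyldiazene | COc1ccc(/N=N/c2ccccc2)cc1Oc1ccccc1Br | intermediate
9 | 3-(2-bromophenoxy)-4-methoxyaniline | COc1ccc(N)cc1Oc1ccccc1Br | intermediate
10 | 2,6-dibromo-3-(2-bromophenoxy)-4-methoxyaniline | COc1cc(Br)c(N)c(Br)c1Oc1ccccc1Br | intermediate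
11 | 2,6-dibromo-3-(2-bromophenoxy)-4-methoxybenzenediazonium bromide | COc1cc(Br)c([N+]#N)c(Br)c1Oc1ccccc1Br.[Br-] | intermediate
12 | 1,2,3-tribromo-4-(2-bromophenoxy)-5-methoxybenzene | COc1cc(Br)c(Br)c(Br)c1Oc1ccccc1Br | intermediate
13 | 3,4,5-tribromo-2-(2-bromophenoxy)phenol | Oc1cc(Br)c(Br)c(Br)c1Oc1ccccc1Br | target
14 | 2-methoxyphenol | COc1ccccc1O | starting material
15 | (2-bromophenyl)boronic acid | OB(O)c1ccccc1Br | starting material

**Count**

Total steps: 7. Longest linear sequence: 7 steps (1 to 13). The diazotisation of aniline is done in the flask within step 2.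

**Steps most likely to fail**

Step 1. Risk: a second C–O cleavage of the dianion, or electron transfer from leftover reductant to the bromine donor and to the freshly formed aryl bromide, would return bromine-free material; bromination on the phenoxide ring is a further possibility. The fallback gives up the ring opening and builds the diaryl ether with the ring B bromine already in place. It sets out from 14 and 15, listed above as commercial starting materials for this purpose only, and comes back to the route at 4. Chan–Lam O-arylation of 2-methoxyphenol 14 with (2-bromophenyl)boronic acid 15 (Cu(OAc)2, pyridine, 4 Å molecular sieves, CH2Cl2, air, rt) should give 1-bromo-2-(2-methoxyphenoxy)benzene F1 without touching the C–Br bond. BBr3 in CH2Cl2 should then cleave the methyl ether to 4.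

Step 6. Risk: slow diazotisation of the weakly basic, doubly ortho-brominated amine, and loss of the diazonium group to hydrogen or hydroxyl in hot aqueous acid before bromine is transferred. The fallback sets out from 10, passes through 11 and comes back at 12, and moves the C–Br bond formation to an isolated, purifiable diazonium surrogate under anhydrous, copper-free conditions. The cold solution of 11 is run into diethylamine and K2CO3 in water at 0 °C, which should give (E)-1-[2,6-dibromo-3-(2-bromophenoxy)-4-methoxyphenyl]-3,3-diethyltriaz-1-ene F2. After chromatography, Me3SiBr in MeCN at 60 °C should release the diazonium ion in the presence of bromide only and give 12.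

Step 5. Risk: incomplete substitution at the crowded position between the amino and aryloxy groups, so that the excess of reagent needed to finish it starts a third bromination ortho to the methoxy group or oxidises the electron-rich aminoanisole. The fallback sets out from 7 and comes back to the route at the target 13. It replaces the donor methyl ether by an electron-withdrawing sulfonate, which deactivates the competing site and lowers the oxidation sensitivity, so that an excess of NBS can be used. MsCl and Et3N in CH2Cl2 should give 2-(2-bromophenoxy)-4-[(E)-phenyldiazenyl]phenyl methanesulfonate F3. Na2S2O4 in aqueous EtOH should cleave the azo group to 4-amino-2-(2-bromophenoxy)phenyl methanesulfonate F4. NBS in MeCN should give 4-amino-3,5-dibromo-2-(2-bromophenoxy)phenyl methanesulfonate F5. Diazotisation (NaNO2, HBr/AcOH) to 2,6-dibromo-3-(2-bromophenoxy)-4-(methanesulfonyloxy)benzenediazonium bromide F6 and treatment with CuBr should give 3,4,5-tribromo-2-(2-bromophenoxy)phenyl methanesulfonate F7. NaOH in aqueous MeOH followed by acidification should then release 13.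

**Further compounds**

F1 | step 1 | 1-bromo-2-(2-methoxyphenoxy)benzene | COc1ccccc1Oc1ccccc1Br
F2 | step 6 | (E)-1-[2,6-dibromo-3-(2-bromophenoxy)-4-methoxyphenyl]-3,3-diethyltriaz-1-ene | CCN(CC)/N=N/c1c(Br)cc(OC)c(Oc2ccccc2Br)c1Br
F3 | step 5 | 2-(2-bromophenoxy)-4-[(E)-phenyldiazenyl]phenyl methanesulfonate | CS(=O)(=O)Oc1ccc(/N=N/c2ccccc2)cc1Oc1ccccc1Br
F4 | step 5 | 4-amino-2-(2-bromophenoxy)phenyl methanesulfonate | CS(=O)(=O)Oc1ccc(N)cc1Oc1ccccc1Br
F5 | step 5 | 4-amino-3,5-dibromo-2-(2-bromophenoxy)phenyl methanesulfonate | CS(=O)(=O)Oc1cc(Br)c(N)c(Br)c1Oc1ccccc1Br
F6 | step 5 | 2,6-dibromo-3-(2-bromophenoxy)-4-(methanesulfonyloxy)benzenediazonium bromide | CS(=O)(=O)Oc1cc(Br)c([N+]#N)c(Br)c1Oc1ccccc1Br.[Br-]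
F7 | step 5 | 3,4,5-tribromo-2-(2-bromophenoxy)phenyl methanesulfonate | CS(=O)(=O)Oc1cc(Br)c(Br)c(Br)c1Oc1ccccc1Br
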